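The constants used here are made up, and the outcome is calculated.

The leftover electrophile at the end of the run is what this flask is about.

electrophile 46 mM; buffer base 3.00 equiv; buffer acid 0.300 equiv; gas 28 mM (held); time 6.0 d

    protonated nucleophile ⇌ nucleophile + acid, settled at all times (K1 = 2.0 × 10⁻⁸ M)
    gas ⇌ nucleophile, rate k2*(csat - [nucleophile]) (k2 = 0.081 h⁻¹, csat = 28 mM)
    buffer acid ⇌ buffer base + acid, settled at all times (K3 = 3.2 × 10⁻⁹ M)
    electrophile + nucleophile → acid + product + leaving group (k4 = 1.8 M⁻¹ h⁻¹)

- part of the electrophile that has reacted at 6.0 d
- pH of the solution at 6.0 d

Two chemists dispute this flask. The first counts supply: into a solution free of nucleophile the gas delivers 2.27 mM h⁻¹, so he has the electrophile's charge delivered in 20.3 h, and he calls the flask finished early. The second counts decay: with [nucleophile] at 28 mM, the electrophile falls pseudo-first-order by a factor e, one e-fold, every 19.8 h, and he counts e-folds.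

My own reckoning joins them through a balance of the nucleophile, leaving its protonated form aside for now. What the gas has delivered is either spent on electrophile or still dissolved. Uptake slows with [nucleophile], and the time integral of [nucleophile] is also what counts the e-folds. Taking the charge as reacted and [nucleophile] at 28 mM, the run time splits into two parts: the e-folds times 19.8 h, plus a lag, the charge and a full solution divided by the supply into an empty solution, here 32.6 h. In this flask that leaves 5.61 e-folds in 144 h, so 0.365% of the electrophile remains and 99.6% has reacted.

The forecast sides with the second chemist: 99.6% reacted and pH 8.72, on “roughly five to six e-folds of electrophile loss over 144 h”.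

The flask gives 99.6% reacted and pH 8.72, so the forecast stands. The first chemist loses, with 56.3% used at 1.50 d; his delivery time grows with the charge, and at 182 mM of electrophile, equivalents and time held, where the answer has moved by 5 points, it is 80.2 h. At the end 2.66 mM of protonated nucleophile stood in this flask. Counted into the lag, it makes 33.8 h, which leaves 0.387% of the electrophile, against 0.38% in the flask.

The neighbour flask is read at 40 h. Taking half the charge as reacted and [nucleophile] at 28 mM, the lag and the e-folds for halving put that state at 36.2 h, earlier than the reading. The computed neighbour has 61.6% reacted.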